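**Retrosynthetic overview**

1. Ring B is made last. Br and Cl are added anti across C3'=C4' of a 4-methylcyclohex-3-en-1-ol (step 15); that ring comes from ring-closing metathesis (step 14) of a C1' carbinol built by chelation-controlled allylation of a ring A ketone (step 13).
2. Ring A is made first and is cut between C2 (the CMe2 carbon) and C3 (the CHBr carbon). C3 is carried as a nitrile carbon and C2 as the inner carbon of an isopropenyl group on C1, so that hydrogen-atom transfer gives a tertiary C2 radical that closes the ring 5-exo-dig and leaves C3 as a ketone (step 5).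
3. Enabling feature: in ring A the heteroatom-free gem-dimethyl carbon C2 sits between the quaternary C1 and the bromomethine C3, five atoms apart along C2–C1–C5–C4–C3. C2 is therefore a latent tertiary radical, C3 a latent carbonyl, and the quaternary C1 holds the two ends together.
4. The C3 ketone can enolise only towards C4, so the C–Br bond is set by vinyl bromide formation and hydrogenation from the open face (steps 6 and 7).
5. The acyclic precursor with the C1/C5 stereodiad comes from ethyl (3R)-4-cyano-3-hydroxybutanoate by two Fráter–Seebach operations (steps 1 to 3).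

Key step: step 5

Remark on the chemistry: locants follow the target name (ring A = cyclopentane C1–C5, ring B = cyclohexane C1'–C6'). The C2 epimers of 4 and the carbinol epimers of 17 are carried on together, because both centres are erased in the following step.

**Route**

Step 1
Reactants: 1 ethyl (3R)-4-cyano-3-hydroxybutanoate; 2 acetone
Product: 4 ethyl (2S,3R)-4-cyano-3-hydroxy-2-(2-hydroxypropan-2-yl)butanoate, via dilithium alkoxide-enolate 3 (not isolated)
Conditions: LiN(iPr)2 (2.2 equiv), THF, −78 to −20 °C; then 2, −78 °C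
Reagents that add atoms: none
Why: Fráter–Seebach hydroxyalkylation, in which the chelated dilithium alkoxide-enolate of the β-hydroxy ester should add to acetone on the face anti to the cyanomethyl group; the C2 configuration is of no consequence because C2 is re-enolised in step 3.

Step 2
Reactants: 4 ethyl (2S,3R)-4-cyano-3-hydroxy-2-(2-hydroxypropan-2-yl)butanoate
Product: 5 ethyl 2-[(1R)-2-cyano-1-hydroxyethyl]-3-methylbut-2-enoate
Conditions: TsOH·H2O (10 mol%), toluene, 60 °C
Reagents that add atoms: none
Why: Acid-catalysed E1 dehydration, in which only the tertiary carbinol can ionise under these mild conditions and loss of the acidic C2 proton should give the conjugated isopropylidene ester, while the secondary hydroxyl needed for chelation in step 3 stays untouched (a deconjugated isopropenyl isomer would give the same dienolate in step 3).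

Step 3
Reactants: 5 ethyl 2-[(1R)-2-cyano-1-hydroxyethyl]-3-methylbut-2-enoate
Product: 7 ethyl (2S,3R)-4-cyano-3-hydroxy-2-methyl-2-(prop-1-en-2-yl)butanoate, via dilithium alkoxide-dienolate 6 (not isolated)
Conditions: LiN(iPr)2 (2.3 equiv), THF–DMPU, −78 °C; then CH3I, −78 to −40 °C
Reagents that add atoms: iodomethane, CI
Why: Deconjugative Fráter–Seebach alkylation, in which γ-deprotonation gives a lithium dienolate held in a six-membered chelate by the butanoate C3 alkoxide and iodomethane should attack the α-carbon on the face anti to the cyanomethyl group, which sets the quaternary centre as (2S) with the isopropenyl group syn and the methyl group anti to the C3 oxygen.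

Step 4
Reactants: 7 ethyl (2S,3R)-4-cyano-3-hydroxy-2-methyl-2-(prop-1-en-2-yl)butanoate
Product: 8 ethyl (2S,3R)-3-{[tert-butyl(dimethyl)silyl]oxy}-4-cyano-2-methyl-2-(prop-1-en-2-yl)butanoate
Conditions: TBSOTf, 2,6-lutidine, CH2Cl2, 0 °C
Reagents that add atoms: tert-butyldimethylsilyl trifluoromethanesulfonate, CC(C)(C)[Si](C)(C)OS(=O)(=O)C(F)(F)F
Why: Silyl ether formation with the reactive silyl triflate should protect the hindered secondary alcohol, which must be masked for the bromination of step 6 and made bulky for the facial control of step 7; no stereocentre is touched.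

Step 5
Reactants: 8 ethyl (2S,3R)-3-{[tert-butyl(dimethyl)silyl]oxy}-4-cyano-2-methyl-2-(prop-1-en-2-yl)butanoate
Product: 10 ethyl (1S,5R)-5-{[tert-butyl(dimethyl)silyl]oxy}-1,2,2-trimethyl-3-oxocyclopentane-1-carboxylate, via ketimine 9 (not isolated)
Conditions: Fe(acac)3 (0.5 equiv), PhSiH3 (3 equiv), EtOH, 60 °C, argon; then aqueous work-up at pH 5
Reagents that add atoms: water, O
Why: An iron hydride formed from Fe(acac)3 and PhSiH3 should transfer a hydrogen atom to the terminal CH2 of the isopropenyl group and give the tertiary radical at the future C2, which adds to the nitrile carbon (the future C3); the iminyl radical is then reduced by divalent iron and protonated by ethanol to ketimine 9, which water hydrolyses to ketone 10. The closest known reaction types are the iron-hydride-initiated reductive cyclisation of alkenyl nitriles to cyclic ketones and the tin-hydride cyclisation of alkyl radicals onto nitriles. Ring A is closed between C2 and C3 in the 5-exo-dig mode, with the nitrile nitrogen left outside the ring. No stereocentre is created, since C2 becomes a CMe2 carbon and C3 a carbonyl carbon, and C1 and C5 are carried unchanged from 8. The step needs cyclisation to outrun reduction of the tertiary radical and needs chemoselective hydrogen-atom transfer; the quaternary C1 between radical and nitrile (gem-disubstituent effect), the single alkene in 8 and the inertness of ester and silyl ether towards the nucleophilic radical should secure both.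

Step 6
Reactants: 10 ethyl (1S,5R)-5-{[tert-butyl(dimethyl)silyl]oxy}-1,2,2-trimethyl-3-oxocyclopentane-1-carboxylate
Product: 11 ethyl (1S,5R)-3-bromo-5-{[tert-butyl(dimethyl)silyl]oxy}-1,2,2-trimethylcyclopent-3-ene-1-carboxylate
Conditions: (PhO)3P, Br2, CH2Cl2, −60 °C; then Et3N and 10, −60 to 40 °C
Reagents that add atoms: bromine, BrBr
Why: Vinyl bromide formation from an enolisable ketone with the halophosphonium reagent (PhO)3PBr2; the ketone can enolise only towards C4 because C2 is quaternary, so a single C3=C4 bromoalkene should form, and the buffered non-aqueous conditions leave the β-silyloxy group in place.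

Step 7
Reactants: 11 ethyl (1S,5R)-3-bromo-5-{[tert-butyl(dimethyl)silyl]oxy}-1,2,2-trimethylcyclopent-3-ene-1-carboxylate
Product: 12 ethyl (1S,3S,5R)-3-bromo-5-{[tert-butyl(dimethyl)silyl]oxy}-1,2,2-trimethylcyclopentane-1-carboxylate
Conditions: H2 (1 atm), Rh/Al2O3 (5 wt%), EtOAc, rt
Reagents that add atoms: none
Why: Heterogeneous syn-hydrogenation, in which rhodium on alumina should add hydrogen to the C3=C4 bond without hydrogenolysis of the C–Br bond and from the face that carries only the C1 methyl group, opposite the cis-disposed silyloxy and ester groups, so that bromine ends on the face of those groups and C3 is set as (S).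

Step 8
Reactants: 12 ethyl (1S,3S,5R)-3-bromo-5-{[tert-butyl(dimethyl)silyl]oxy}-1,2,2-trimethylcyclopentane-1-carboxylate
Product: 13 [(1R,3S,5R)-3-bromo-5-{[tert-butyl(dimethyl)silyl]oxy}-1,2,2-trimethylcyclopentyl]methanol
Conditions: i-Bu2AlH (3 equiv), CH2Cl2, −78 to 0 °C
Reagents that add atoms: none
Why: Aluminium hydride reduction of the hindered ester should give the neopentyl primary alcohol, and the secondary bromide and the silyl ether are inert to i-Bu2AlH at low temperature (the descriptor at C1 changes only through the priority rules).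

Step 9
Reactants: 13 [(1R,3S,5R)-3-bromo-5-{[tert-butyl(dimethyl)silyl]oxy}-1,2,2-trimethylcyclopentyl]methanol
Product: 14 (1S,3S,5R)-3-bromo-5-{[tert-butyl(dimethyl)silyl]oxy}-1,2,2-trimethylcyclopentane-1-carbaldehyde
Conditions: Dess–Martin periodinane, CH2Cl2, rt
Reagents that add atoms: none
Why: Dess–Martin oxidation should give the non-enolisable aldehyde without touching the bromide or the silyl ether.

Step 10
Reactants: 14 (1S,3S,5R)-3-bromo-5-{[tert-butyl(dimethyl)silyl]oxy}-1,2,2-trimethylcyclopentane-1-carbaldehyde; 15 4-bromo-2-methylbut-1-ene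
Product: 17 1-[(1R,3S,5R)-3-bromo-5-{[tert-butyl(dimethyl)silyl]oxy}-1,2,2-trimethylcyclopentyl]-4-methylpent-4-en-1-ol (both carbinol epimers), via Grignard reagent 16 (not isolated)
Conditions: 15, Mg, THF, rt; then 14, −78 to 0 °C
Reagents that add atoms: none
Why: Grignard addition to the aldehyde brings in C6', C5', C4' and the C4' methyl group, and the new carbinol centre may form as a mixture because it is oxidised in step 11.

Step 11
Reactants: 17 1-[(1R,3S,5R)-3-bromo-5-{[tert-butyl(dimethyl)silyl]oxy}-1,2,2-trimethylcyclopentyl]-4-methylpent-4-en-1-ol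
Product: 18 1-[(1S,3S,5R)-3-bromo-5-{[tert-butyl(dimethyl)silyl]oxy}-1,2,2-trimethylcyclopentyl]-4-methylpent-4-en-1-one
Conditions: Dess–Martin periodinane, CH2Cl2, rt
Reagents that add atoms: none
Why: Dess–Martin oxidation of the hindered secondary alcohol should give the ketone that becomes C1', and both epimers of 17 converge.

Step 12
Reactants: 18 1-[(1S,3S,5R)-3-bromo-5-{[tert-butyl(dimethyl)silyl]oxy}-1,2,2-trimethylcyclopentyl]-4-methylpent-4-en-1-one
Product: 19 1-[(1S,3S,5R)-3-bromo-5-hydroxy-1,2,2-trimethylcyclopentyl]-4-methylpent-4-en-1-one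
Conditions: HF·pyridine, THF, 0 °C to rt
Reagents that add atoms: none
Why: Fluoride-mediated desilylation under acidic conditions frees the C5 hydroxyl needed for chelation in step 13 and should avoid base-induced retro-aldol cleavage of the β-hydroxy ketone.

Step 13
Reactants: 19 1-[(1S,3S,5R)-3-bromo-5-hydroxy-1,2,2-trimethylcyclopentyl]-4-methylpent-4-en-1-one; 20 allylmagnesium bromide
Product: 22 (4R)-4-[(1S,3S,5R)-3-bromo-5-hydroxy-1,2,2-trimethylcyclopentyl]-7-methylocta-1,7-dien-4-ol, via bromomagnesium alkoxide 21 (not isolated)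
Conditions: CH2=CHCH2MgBr (3 equiv), CH2Cl2–Et2O, −78 °C
Reagents that add atoms: none
Why: Chelation-controlled Grignard addition, in which the first equivalent forms the magnesium alkoxide of the C5 hydroxyl, this chelates the ketone oxygen in a six-membered ring cis-fused to ring A, and the allyl reagent should attack the carbonyl face syn to the C1 methyl group and anti to the gem-dimethyl carbon C2, which sets the carbinol carbon as (R).

Step 14
Reactants: 22 (4R)-4-[(1S,3S,5R)-3-bromo-5-hydroxy-1,2,2-trimethylcyclopentyl]-7-methylocta-1,7-dien-4-ol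
Product: 23 (1R)-1-[(1S,3S,5R)-3-bromo-5-hydroxy-1,2,2-trimethylcyclopentyl]-4-methylcyclohex-3-en-1-ol
Conditions: second-generation Grubbs catalyst RuCl2(=CHPh)(PCy3)(H2IMes) (5 mol%), CH2Cl2, 40 °C
Reagents that add atoms: none
Why: Ring-closing metathesis between the allyl group and the 1,1-disubstituted alkene should close ring B as the trisubstituted C3'=C4' alkene with loss of ethene; no stereocentre is touched.

Step 15
Reactants: 23 (1R)-1-[(1S,3S,5R)-3-bromo-5-hydroxy-1,2,2-trimethylcyclopentyl]-4-methylcyclohex-3-en-1-ol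
Product: 25 (1R,3S,4S)-3-bromo-1-[(1S,3S,5R)-3-bromo-5-hydroxy-1,2,2-trimethylcyclopentyl]-4-chloro-4-methylcyclohexan-1-ol, via titanium diolate 24 (not isolated)
Conditions: ClTi(OiPr)3 (1.1 equiv), hexanes–CH2Cl2, rt; then NBS (1.1 equiv), −20 °C
Reagents that add atoms: N-bromosuccinimide, O=C1CCC(=O)N1Br; chlorotitanium triisopropoxide, CC(C)O[Ti](Cl)(OC(C)C)OC(C)C
Why: Titanium-alkoxide-directed bromochlorination of a homoallylic alcohol, in which NBS should form the bromonium ion on the face of the C3'=C4' bond opposite the C1' oxygen and chloride held on titanium at that oxygen is delivered to the tertiary C4' on the oxygen face (anti opening at the more substituted carbon), which places chlorine cis and bromine trans to the C1' hydroxyl and sets C3' as (S) and C4' as (S).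

**Compound list**

1 | ethyl (3R)-4-cyano-3-hydroxybutanoate | N#CC[C@@H](O)CC(=O)OCC | starting material
2 | acetone | CC(C)=O | starting material
3 | dilithium alkoxide-enolate of 1 | N#CC[C@@H](O[Li])C=C(O[Li])OCC | intermediate (not isolated)
4 | ethyl (2S,3R)-4-cyano-3-hydroxy-2-(2-hydroxypropan-2-yl)butanoate | N#CC[C@@H](O)[C@@H](C(C)(C)O)C(=O)OCC | intermediate
5 | ethyl 2-[(1R)-2-cyano-1-hydroxyethyl]-3-methylbut-2-enoate | N#CC[C@@H](O)C(=C(C)C)C(=O)OCC | intermediate
6 | dilithium alkoxide-dienolate of 5 | N#CC[C@@H](O[Li])C(C(C)=C)=C(O[Li])OCC | intermediate (not isolated)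
7 | ethyl (2S,3R)-4-cyano-3-hydroxy-2-methyl-2-(prop-1-en-2-yl)butanoate | N#CC[C@@H](O)[C@@](C(C)=C)(C)C(=O)OCC | intermediate
8 | ethyl (2S,3R)-3-{[tert-butyl(dimethyl)silyl]oxy}-4-cyano-2-methyl-2-(prop-1-en-2-yl)butanoate | N#CC[C@@H](O[Si](C)(C)C(C)(C)C)[C@@](C(C)=C)(C)C(=O)OCC | intermediate
9 | ethyl (1S,5R)-5-{[tert-butyl(dimethyl)silyl]oxy}-3-imino-1,2,2-trimethylcyclopentane-1-carboxylate | CC1(C)C(=N)C[C@@H](O[Si](C)(C)C(C)(C)C)[C@@]1(C)C(=O)OCC | intermediate (not isolated)
10 | ethyl (1S,5R)-5-{[tert-butyl(dimethyl)silyl]oxy}-1,2,2-trimethyl-3-oxocyclopentane-1-carboxylate | CC1(C)C(=O)C[C@@H](O[Si](C)(C)C(C)(C)C)[C@@]1(C)C(=O)OCC | intermediate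
11 | ethyl (1S,5R)-3-bromo-5-{[tert-butyl(dimethyl)silyl]oxy}-1,2,2-trimethylcyclopent-3-ene-1-carboxylate | CC1(C)C(Br)=C[C@@H](O[Si](C)(C)C(C)(C)C)[C@@]1(C)C(=O)OCC | intermediate
12 | ethyl (1S,3S,5R)-3-bromo-5-{[tert-butyl(dimethyl)silyl]oxy}-1,2,2-trimethylcyclopentane-1-carboxylate | CC1(C)[C@@H](Br)C[C@@H](O[Si](C)(C)C(C)(C)C)[C@@]1(C)C(=O)OCC | intermediate
13 | [(1R,3S,5R)-3-bromo-5-{[tert-butyl(dimethyl)silyl]oxy}-1,2,2-trimethylcyclopentyl]methanol | CC1(C)[C@@H](Br)C[C@@H](O[Si](C)(C)C(C)(C)C)[C@@]1(C)CO | intermediate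
14 | (1S,3S,5R)-3-bromo-5-{[tert-butyl(dimethyl)silyl]oxy}-1,2,2-trimethylcyclopentane-1-carbaldehyde | CC1(C)[C@@H](Br)C[C@@H](O[Si](C)(C)C(C)(C)C)[C@@]1(C)C=O | intermediate
15 | 4-bromo-2-methylbut-1-ene | C=C(C)CCBr | starting material
16 | (3-methylbut-3-en-1-yl)magnesium bromide | C=C(C)CC[Mg]Br | intermediate (not isolated)
17 | 1-[(1R,3S,5R)-3-bromo-5-{[tert-butyl(dimethyl)silyl]oxy}-1,2,2-trimethylcyclopentyl]-4-methylpent-4-en-1-ol (both carbinol epimers) | CC1(C)[C@@H](Br)C[C@@H](O[Si](C)(C)C(C)(C)C)[C@@]1(C)C(O)CCC(C)=C | intermediate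
18 | 1-[(1S,3S,5R)-3-bromo-5-{[tert-butyl(dimethyl)silyl]oxy}-1,2,2-trimethylcyclopentyl]-4-methylpent-4-en-1-one | CC1(C)[C@@H](Br)C[C@@H](O[Si](C)(C)C(C)(C)C)[C@@]1(C)C(=O)CCC(C)=C | intermediate
19 | 1-[(1S,3S,5R)-3-bromo-5-hydroxy-1,2,2-trimethylcyclopentyl]-4-methylpent-4-en-1-one | CC1(C)[C@@H](Br)C[C@@H](O)[C@@]1(C)C(=O)CCC(C)=C | intermediate
20 | allylmagnesium bromide | C=CC[Mg]Br | starting material
21 | bromomagnesium alkoxide of 19 | CC1(C)[C@@H](Br)C[C@@H](O[Mg]Br)[C@@]1(C)C(=O)CCC(C)=C | intermediate (not isolated)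
22 | (4R)-4-[(1S,3S,5R)-3-bromo-5-hydroxy-1,2,2-trimethylcyclopentyl]-7-methylocta-1,7-dien-4-ol | CC1(C)[C@@H](Br)C[C@@H](O)[C@@]1(C)[C@@](CC=C)(O)CCC(C)=C | intermediate
23 | (1R)-1-[(1S,3S,5R)-3-bromo-5-hydroxy-1,2,2-trimethylcyclopentyl]-4-methylcyclohex-3-en-1-ol | CC1(C)[C@@H](Br)C[C@@H](O)[C@@]1(C)[C@@]1(O)CCC(C)=CC1 | intermediate
24 | chloro(isopropoxy)titanium 1,3-diolate of 23 | CC1(C)[C@@H](Br)C[C@@H](O[Ti]2(Cl)OC(C)C)[C@@]1(C)[C@@]1(O2)CCC(C)=CC1 | intermediate (not isolated)
25 | (1R,3S,4S)-3-bromo-1-[(1S,3S,5R)-3-bromo-5-hydroxy-1,2,2-trimethylcyclopentyl]-4-chloro-4-methylcyclohexan-1-ol | CC1(C)[C@@H](Br)C[C@@H](O)[C@@]1(C)[C@@]1(O)CC[C@](C)(Cl)[C@@H](Br)C1 | target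

**Step count and risks**

Total step count: 15. Longest linear sequence: 15 steps (1 to 25).

Steps most likely to fail:

Step 15. Transannular capture of the bromonium ion by the C1' oxygen may outrun chloride delivery, or the bromonium ion may form on the oxygen face and be opened diaxially to the wrong diastereomer. The fallback sets out from 23 and makes the oxygen bridge on purpose. NBS alone in CH2Cl2 at 0 °C should give the bromo ether 2-endo-bromo-4-[(1S,3S,5R)-3-bromo-5-hydroxy-1,2,2-trimethylcyclopentyl]-1-methyl-7-oxabicyclo[2.2.1]heptane F1, in which the bridge fixes bromine anti to oxygen. TiCl4 in CH2Cl2 at −78 °C should then ionise the C–O bond at the methyl-bearing bridgehead with assistance from the antiperiplanar bromine and return chloride to C4' on the oxygen face, while the other bridgehead is deactivated by the β-oxygen and has no such assistance. This comes back to the route at 25.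

Step 7. Hydrogenolysis of the vinylic C–Br bond or hydrogen delivery from the hindered face may erode the yield or the C3 configuration. The fallback sets out from ketone 10 and replaces catalytic hydrogenation by a radical hydrogen-atom transfer to an α-bromo radical. Hydrazine hydrate in EtOH should give the hydrazone ethyl (1S,5R)-5-{[tert-butyl(dimethyl)silyl]oxy}-3-hydrazinylidene-1,2,2-trimethylcyclopentane-1-carboxylate F2. CuBr2 and LiOtBu in THF should convert it into the gem-dibromide ethyl (1S,5R)-3,3-dibromo-5-{[tert-butyl(dimethyl)silyl]oxy}-1,2,2-trimethylcyclopentane-1-carboxylate F3. One equivalent of Bu3SnH with Et3B and air in toluene at −78 °C should remove one bromine, the α-bromo radical taking hydrogen from the face of the C1 methyl group. This comes back to the route at 12.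

Step 13. Addition through non-chelated conformers of the very reactive allylmagnesium reagent may give poor facial selectivity, and the magnesium aldolate may open by retro-aldol cleavage. The fallback sets out from 19 and delivers the allyl group through a temporary boron tether. Triallylborane in THF at −78 °C should give the diallylboryl ether of 19 F4. On warming, the ketone oxygen binds boron and one allyl group is transferred inside the bicyclic transition state to the carbonyl face syn to the C1 methyl group, which should give the cyclic allylboronate of 22 F5. Aqueous NaOH then frees the diol. This comes back to the route at 22.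

**Further compounds**

F1 | step 15 | 2-endo-bromo-4-[(1S,3S,5R)-3-bromo-5-hydroxy-1,2,2-trimethylcyclopentyl]-1-methyl-7-oxabicyclo[2.2.1]heptane | CC1(C)[C@@H](Br)C[C@@H](O)[C@@]1(C)[C@@]12CC[C@](C)(O2)[C@@H](Br)C1
F2 | step 7 | ethyl (1S,5R)-5-{[tert-butyl(dimethyl)silyl]oxy}-3-hydrazinylidene-1,2,2-trimethylcyclopentane-1-carboxylate | CC1(C)C(=NN)C[C@@H](O[Si](C)(C)C(C)(C)C)[C@@]1(C)C(=O)OCC
F3 | step 7 | ethyl (1S,5R)-3,3-dibromo-5-{[tert-butyl(dimethyl)silyl]oxy}-1,2,2-trimethylcyclopentane-1-carboxylate | CC1(C)C(Br)(Br)C[C@@H](O[Si](C)(C)C(C)(C)C)[C@@]1(C)C(=O)OCC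
F4 | step 13 | diallylboryl ether of 19 | CC1(C)[C@@H](Br)C[C@@H](OB(CC=C)CC=C)[C@@]1(C)C(=O)CCC(C)=C
F5 | step 13 | cyclic allylboronate of 22 | CC1(C)[C@@H](Br)C[C@@H](OB(CC=C)O2)[C@@]1(C)[C@]2(CC=C)CCC(C)=C
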